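**Proposed synthesis of piscisoflavone A by closure of ring C at C4–C4a**

## The problem

Piscisoflavone A is a 3-arylchromen-4-one. Ring A carries one hydroxyl at C7 and is fused to the γ-pyranone ring C. C3 is bonded to C1' of ring B, which has hydroxyls at C2' and C4', a prenyl group at C3' between them and a methoxy group at C5'.

There are no stereocentres, so every question of control is regiochemical: four contiguous substituents must be placed on ring B, and ring C must be fused to ring A at the correct carbon. The one methyl ether has to be kept distinct from three phenols, so the temporary groups cannot be methyl ethers.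

The prenyl group sits between two phenols and closes to a chroman under protic or Lewis acid; it is also lost to hydrogenation. It must therefore arrive late, and the last deprotection must not be acidic. The pyranone opens at C2 under aqueous hydroxide. The C2' oxygen lies next to the three-carbon unit that becomes C2–C4 and, if free, captures either end of it to give a benzofuran or a benzofuranone.

The feature that allows the chosen key step is that C4a is ortho to O1 and para to the C7 oxygen. An acyl cation at C4, held to ring A through O1–C2=C3, reaches C4a in a six-membered transition state and is directed there electronically. Ring B is bonded to C3 and cannot compete, since attack there would require a four-membered ring.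

## Retrosynthesis

**Target 18 to bromide 15.** The three phenols of 18 are unmasked last from triester 17 by methanolysis, the only kind of deprotection the o-prenylphenol tolerates safely. The C3'–prenyl bond of 17 is cut next, back to aryl bromide 15 and prenylstannane 16 (Stille coupling). The alternative, carrying the prenyl group through ring construction, is ruled out by the acid used to close ring C, to which a bromine is inert. Aryl esters are chosen as masks because they survive strong acid, make the C2' oxygen non-nucleophilic and leave under mild base.

**Bromide 15 to acid 13 (key disconnection).** Ring C is opened at C4–C4a. The precursor is the 3-aryloxy-2-arylacrylic acid 13, activated in the flask as mixed anhydride 14. Compared with the usual deoxybenzoin route (O1–C2 closure), this cut uses a simple resorcinol monoester as ring A and needs no separate C2 insertion on a ketone flanked by a C2' oxygen. The forward reaction must close at C4a and not at the carbon between the two ring A oxygens, and must not disturb the esters or the bromide.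

**Acid 13 to tosylate 10 and phenol 11.** The acid is stored as tert-butyl ester 12, so that it can be released by acid alone while the three aryl esters stay on; saponification would strip them. The O1–C2 bond of 12 is then cut to enol tosylate 10 and commercial resorcinol monobenzoate 11 (vinylic substitution). The benzoate is preferred to the monoacetate because it is crystalline, pure and known to survive carbonate-mediated O-functionalisation of the free phenol.

**Tosylate 10 to aldehyde 7 and diazo ester 8.** Tosylate 10 comes from the enol of α-formyl ester 9. Formylating an arylacetate would need an ester enolate next to the C2' acyloxy group, which would take the acyl group. Instead the C1'–C3 bond is formed by an acid-catalysed reaction of aldehyde 7 with tert-butyl diazoacetate 8, in which the aryl group shifts to the diazo carbon. The aldehyde carbon becomes C2, and two steps (homologation, formylation) collapse into one.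

**Aldehyde 7 to isovanillin 1.** The pivalates of 7 come off to give bromoresorcinol aldehyde 6, whose bromine is placed between the two hydroxyls of aldehyde 5. Aldehyde 5 is the formylation product of 4-methoxyresorcinol 3, and 3 arises from isovanillin 1 by Dakin-type oxidation. Each of these substitutions has only one strongly activated site, so the ring B pattern is fixed without isomer separation.

## Roads not taken

**Alternative 1:** Ring B is cut at C2'–C3' and C4'–C5'. In the forward step the 2-methoxyfuran A1, which carries the chromone at its C4, adds across the prenyl-substituted alkynylboronate A2. The oxygen bridge of the adduct opens toward the methoxy-bearing carbon and the ring aromatises to phenol A3, with boron at C4'.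
- Merits: ring B and all four of its substituents arise in one convergent step, the chromone is made early on simple material, and the route would be shorter than the chosen one.
- Weak points: alkynyl pinacolboronates are sluggish dienophiles, 2-methoxyfurans are fragile, and nothing in A1 or A2 strongly enforces the required orientation. After the key step, A3 still needs C–B oxidation beside an enone that epoxidises under basic peroxide, and acidic removal of the acetal beside an o-prenylphenol.
- Comparison: this route is better in step count and convergence. The chosen plan offers instead a sequence in which every step is a known reaction type, a ring B pattern fixed by classical aromatic substitution, and a base-only end-game.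

**Alternative 2:** Ring C is cut at O1–C8a. The enolate oxygen of the α-formyl ketone A4 displaces an ortho fluoride with K2CO3 in DMF, giving the fully protected, already prenylated isoflavone A5.
- Merits: the site of fusion on ring A is fixed by where the fluorine sits, so there is no C4a versus C8 question. The closure is basic, so the prenyl group can be carried from the start and no late organotin step is needed.
- Weak points: the fluoride is activated only by the ortho ketone, which is itself weakened by the para alkoxy donor. The formyl group of A4 can be lost by retro-Claisen cleavage under the same base. A4 needs a prenylated, protected ring B arylacetic unit that costs about as many steps as ring B does here. Three acetal groups must finally be removed with acid beside the prenyl group flanked by two phenols.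
- Comparison: this route is equal or better in regiocontrol on ring A and avoids tin. The chosen plan sets against that the non-acidic final deprotection and an unfunctionalised resorcinol ester as ring A.

**Alternative 3:** Ring B is cut at C1'–C2' and traced to a four-membered ring. Heating cyclobutenone A6 opens it to a dienylketene, which undergoes six-electron electrocyclisation and tautomerises to phenol A7.
- Merits: the contiguous substituents are programmed by the order of additions to a squaric acid diester, the key step is thermal and neutral, and the C2' hydroxyl appears free without a protecting group.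
- Weak points: A6 needs two differentiated alkoxy groups, a prenyl nucleophile that must add without allylic transposition, and a vinyl-metal partner that already carries an electrophilic chromone. The path to A6 is therefore long and delicate. A7 must still lose a tert-butyl ether and an acetal under acid beside the o-prenylphenol.
- Comparison: regiocontrol on ring B is more elegant than here. The chosen plan is shorter, takes the ring B oxygen pattern from isovanillin, and ends under mild base.

Key step: step 9

## Route

Assumption: the alkenes of 9, 10, 12, 13 and 14 are drawn as the isomers expected to predominate; their geometry is lost in step 9, so a mixture would serve equally.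

Step 1
Reactants: 1 isovanillin (3-hydroxy-4-methoxybenzaldehyde)
Product: 3 4-methoxybenzene-1,3-diol, via aryl formate 2 (not isolated)
Conditions: mCPBA, CH2Cl2, 0 °C to rt; then MeOH, Et3N (cat.), rt
Reagents that add atoms: 3-chloroperbenzoic acid (mCPBA), OOC(=O)c1cccc(Cl)c1
Why: Dakin-type Baeyer–Villiger oxidation; the electron-rich aryl group (para methoxy) migrates to oxygen to give formate 2, which is methanolysed in the same flask.

Step 2
Reactants: 3 4-methoxybenzene-1,3-diol
Product: 5 2,4-dihydroxy-5-methoxybenzaldehyde, via iminium chloride 4 (not isolated)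
Conditions: POCl3, DMF, MeCN, 0 °C to rt; then H2O, 50 °C
Reagents that add atoms: N,N-dimethylformamide, CN(C)C=O; water, O
Why: Vilsmeier–Haack formylation; the chloroiminium ion attacks the carbon para to one hydroxyl and ortho to the other, the position between the hydroxyls being more hindered, and water hydrolyses iminium 4.

Step 3
Reactants: 5 2,4-dihydroxy-5-methoxybenzaldehyde
Product: 6 3-bromo-2,4-dihydroxy-5-methoxybenzaldehyde
Conditions: NBS, MeCN, 0 °C
Reagents that add atoms: N-bromosuccinimide, O=C1CCC(=O)N1Br
Why: Electrophilic aromatic bromination; C3 is the only free position ortho to both hydroxyls, whereas C6 is meta to both and ortho to the formyl group.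

Step 4
Reactants: 6 3-bromo-2,4-dihydroxy-5-methoxybenzaldehyde
Product: 7 3-bromo-5-methoxy-2,4-bis(pivaloyloxy)benzaldehyde
Conditions: PivCl, Et3N, DMAP (cat.), CH2Cl2, 0 °C to rt
Reagents that add atoms: pivaloyl chloride, CC(C)(C)C(Cl)=O
Why: DMAP-catalysed O-acylation; pivalates have no α-hydrogens, resist acyl transfer to phenoxide in steps 6 and 7, are inert to the acid of steps 5, 8 and 9, and keep the C2' oxygen non-nucleophilic.

Step 5
Reactants: 7 3-bromo-5-methoxy-2,4-bis(pivaloyloxy)benzaldehyde; 8 tert-butyl diazoacetate
Product: 9 tert-butyl (Z)-2-[3-bromo-5-methoxy-2,4-bis(pivaloyloxy)phenyl]-3-hydroxyprop-2-enoate (enol form of the α-formyl ester)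
Conditions: HBF4·OEt2 (10 mol %), CH2Cl2, −78 °C to rt
Reagents that add atoms: none
Why: Brønsted acid-catalysed aldehyde–diazoacetate homologation with 1,2-aryl shift (the aryl-migration branch of the Roskamp-type reaction); the diazo carbon adds to the protonated aldehyde, the aryl group migrates to it as N2 leaves, and the α-formyl ester appears as its hydrogen-bonded Z enol. No ester enolate is generated beside the C2' pivalate.

Step 6
Reactants: 9 tert-butyl (Z)-2-[3-bromo-5-methoxy-2,4-bis(pivaloyloxy)phenyl]-3-hydroxyprop-2-enoate
Product: 10 tert-butyl (E)-2-[3-bromo-5-methoxy-2,4-bis(pivaloyloxy)phenyl]-3-(tosyloxy)prop-2-enoate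
Conditions: TsCl, Et3N, N-methylimidazole (cat.), CH2Cl2, 0 °C
Reagents that add atoms: 4-toluenesulfonyl chloride, Cc1ccc(cc1)S(Cl)(=O)=O
Why: O-sulfonylation of the enol through the N-sulfonylimidazolium salt; amine, non-chelating conditions are known to favour the E enol tosylate of α-formyl esters, and sulfonylation is fast enough to outrun any acyl shift from the C2' pivalate.

Step 7
Reactants: 10 tert-butyl (E)-2-[3-bromo-5-methoxy-2,4-bis(pivaloyloxy)phenyl]-3-(tosyloxy)prop-2-enoate; 11 resorcinol monobenzoate (3-hydroxyphenyl benzoate)
Product: 12 tert-butyl (E)-3-[3-(benzoyloxy)phenoxy]-2-[3-bromo-5-methoxy-2,4-bis(pivaloyloxy)phenyl]prop-2-enoate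
Conditions: K2CO3, DABCO (10 mol %), MeCN, rt
Reagents that add atoms: none
Why: Nucleophilic vinylic substitution (addition–elimination) of the phenoxide at the β-carbon of the tosyloxyacrylate, assisted by DABCO as nucleophilic catalyst; it forms O1–C2 and should give the more stable E aryloxyacrylate. Resorcinol monobenzoate is routinely O-functionalised under carbonate conditions without loss of the benzoate.

Step 8
Reactants: 12 tert-butyl (E)-3-[3-(benzoyloxy)phenoxy]-2-[3-bromo-5-methoxy-2,4-bis(pivaloyloxy)phenyl]prop-2-enoate
Product: 13 (E)-3-[3-(benzoyloxy)phenoxy]-2-[3-bromo-5-methoxy-2,4-bis(pivaloyloxy)phenyl]prop-2-enoic acid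
Conditions: CF3CO2H, CH2Cl2, 0 °C to rt
Reagents that add atoms: none
Why: Acidolysis of the tert-butyl ester with loss of isobutene; aryl pivalates, the aryl benzoate, the bromide and the push–pull enol ether are stable to trifluoroacetic acid.

Step 9
Reactants: 13 (E)-3-[3-(benzoyloxy)phenoxy]-2-[3-bromo-5-methoxy-2,4-bis(pivaloyloxy)phenyl]prop-2-enoic acid
Product: 15 7-(benzoyloxy)-3-[3-bromo-5-methoxy-2,4-bis(pivaloyloxy)phenyl]chromen-4-one, via trifluoroacetic mixed anhydride 14 (not isolated)
Conditions: (CF3CO)2O, CH2Cl2, 0 °C; then TfOH (10 mol %), 0 °C to rt
Reagents that add atoms: none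
Why: Intramolecular Friedel–Crafts acylation: trifluoroacetic anhydride converts acid 13 into mixed anhydride 14, and catalytic TfOH ionises it to an acylium ion stabilised as an aryloxy-substituted oxocarbenium/ketene resonance form. In that form C2=C3 has little double-bond character, so the E isomer rotates and brings the acyl carbon next to ring A. Electrophilic substitution at the ring A carbon ortho to the ether oxygen and para to the benzoyloxy group, followed by proton loss, forms C4–C4a and closes ring C as a six-membered ring, exo with respect to the acyl C=O. The closest known reactions are the acid-mediated cyclisation of 3-aryloxyacrylic acids to chromones and anhydride-promoted ring closures of aryl-tethered acids. No stereocentre is formed. The selectivity needed is C4a over the carbon between the two ring A oxygens, and the para relationship to the C7 acyloxy donor together with the lower hindrance should secure it. Ring B cannot be acylated because that would need a four-membered ring and the ring is deactivated; the pivaloylated C2' oxygen is too poor a nucleophile to lactonise, and the bromide and esters are inert to the acid.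

Step 10
Reactants: 15 7-(benzoyloxy)-3-[3-bromo-5-methoxy-2,4-bis(pivaloyloxy)phenyl]chromen-4-one; 16 tributyl(3-methylbut-2-enyl)stannane
Product: 17 7-(benzoyloxy)-3-[5-methoxy-3-(3-methylbut-2-enyl)-2,4-bis(pivaloyloxy)phenyl]chromen-4-one
Conditions: Pd2(dba)3 (5 mol %), XPhos (12 mol %), dioxane, 90 °C
Reagents that add atoms: none
Why: Stille cross-coupling; the bulky electron-rich phosphine lets zerovalent palladium insert into the doubly ortho-substituted C–Br bond, the allyl group transfers from tin, and reductive elimination at the less substituted allyl terminus should give the linear prenyl arene. The neutral conditions spare the esters and the pyranone.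

Step 11
Reactants: 17 7-(benzoyloxy)-3-[5-methoxy-3-(3-methylbut-2-enyl)-2,4-bis(pivaloyloxy)phenyl]chromen-4-one
Product: 18 piscisoflavone A
Conditions: K2CO3, MeOH–THF, rt to 40 °C; then aq. NH4Cl
Reagents that add atoms: none
Why: Base-mediated transesterification of three aryl esters with methanol; the activated C7 benzoate should go first, and the resulting C7 phenoxide, para to the carbonyl-bearing carbon, deactivates the pyranone toward methoxide while the pivalates are cleaved. The buffered work-up avoids acid-induced chroman formation.

## Compound list

1 | isovanillin (3-hydroxy-4-methoxybenzaldehyde) | COc1ccc(C=O)cc1O | starting material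
2 | 3-hydroxy-4-methoxyphenyl formate | COc1ccc(OC=O)cc1O | intermediate (not isolated)
3 | 4-methoxybenzene-1,3-diol | COc1ccc(O)cc1O | intermediate
4 | N-[(2,4-dihydroxy-5-methoxyphenyl)methylidene]-N-methylmethanaminium chloride | COc1cc(C=[N+](C)C)c(O)cc1O.[Cl-] | intermediate (not isolated)
5 | 2,4-dihydroxy-5-methoxybenzaldehyde | COc1cc(C=O)c(O)cc1O | intermediate
6 | 3-bromo-2,4-dihydroxy-5-methoxybenzaldehyde | COc1cc(C=O)c(O)c(Br)c1O | intermediate
7 | 3-bromo-5-methoxy-2,4-bis(pivaloyloxy)benzaldehyde | COc1cc(C=O)c(OC(=O)C(C)(C)C)c(Br)c1OC(=O)C(C)(C)C | intermediate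
8 | tert-butyl diazoacetate | CC(C)(C)OC(=O)C=[N+]=[N-] | starting material
9 | tert-butyl (Z)-2-[3-bromo-5-methoxy-2,4-bis(pivaloyloxy)phenyl]-3-hydroxyprop-2-enoate | O/C=C(\C(=O)OC(C)(C)C)c1cc(OC)c(OC(=O)C(C)(C)C)c(Br)c1OC(=O)C(C)(C)C | intermediate
10 | tert-butyl (E)-2-[3-bromo-5-methoxy-2,4-bis(pivaloyloxy)phenyl]-3-(tosyloxy)prop-2-enoate | Cc1ccc(cc1)S(=O)(=O)O/C=C(/C(=O)OC(C)(C)C)c1cc(OC)c(OC(=O)C(C)(C)C)c(Br)c1OC(=O)C(C)(C)C | intermediate
11 | resorcinol monobenzoate (3-hydroxyphenyl benzoate) | O=C(Oc1cccc(O)c1)c1ccccc1 | starting material
12 | tert-butyl (E)-3-[3-(benzoyloxy)phenoxy]-2-[3-bromo-5-methoxy-2,4-bis(pivaloyloxy)phenyl]prop-2-enoate | O=C(Oc1cccc(O/C=C(/C(=O)OC(C)(C)C)c2cc(OC)c(OC(=O)C(C)(C)C)c(Br)c2OC(=O)C(C)(C)C)c1)c1ccccc1 | intermediate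
13 | (E)-3-[3-(benzoyloxy)phenoxy]-2-[3-bromo-5-methoxy-2,4-bis(pivaloyloxy)phenyl]prop-2-enoic acid | O=C(Oc1cccc(O/C=C(/C(=O)O)c2cc(OC)c(OC(=O)C(C)(C)C)c(Br)c2OC(=O)C(C)(C)C)c1)c1ccccc1 | intermediate
14 | mixed anhydride of 13 with trifluoroacetic acid | O=C(Oc1cccc(O/C=C(/C(=O)OC(=O)C(F)(F)F)c2cc(OC)c(OC(=O)C(C)(C)C)c(Br)c2OC(=O)C(C)(C)C)c1)c1ccccc1 | intermediate (not isolated)
15 | 7-(benzoyloxy)-3-[3-bromo-5-methoxy-2,4-bis(pivaloyloxy)phenyl]chromen-4-one | COc1cc(-c2coc3cc(OC(=O)c4ccccc4)ccc3c2=O)c(OC(=O)C(C)(C)C)c(Br)c1OC(=O)C(C)(C)C | intermediate
16 | tributyl(3-methylbut-2-enyl)stannane | CCCC[Sn](CCCC)(CCCC)CC=C(C)C | starting material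
17 | 7-(benzoyloxy)-3-[5-methoxy-3-(3-methylbut-2-enyl)-2,4-bis(pivaloyloxy)phenyl]chromen-4-one | COc1cc(-c2coc3cc(OC(=O)c4ccccc4)ccc3c2=O)c(OC(=O)C(C)(C)C)c(CC=C(C)C)c1OC(=O)C(C)(C)C | intermediate
18 | piscisoflavone A | COc1cc(-c2coc3cc(O)ccc3c2=O)c(O)c(CC=C(C)C)c1O | target

## Step count and risk

Total steps: 11. Longest linear sequence: 11 steps, from isovanillin 1 to 18; compounds 8, 11 and 16 enter as purchased materials.

**Step 9 (key step).** The most likely failure is slow ring closure, because ring A carries only an acyloxy donor. The activated acid could then be diverted by attack of the C2' pivaloyloxy oxygen on the acyl carbon with loss of the pivaloyl group, by trifluoroacetylation of ring A, or by closure at the carbon between the two ring A oxygens. The fallback sets out from 13 and replaces the anhydride/Brønsted acid activation by a preformed acyl chloride and a Lewis acid. Oxalyl chloride with catalytic DMF would give the acid chloride F1, and SnCl4 in CH2Cl2 at low temperature would close it to 15, where the route is rejoined.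

**Step 5.** The migrating aryl group is deactivated by bromine and two acyloxy groups, so the competing 1,2-hydride shift (leading to a β-keto ester) or simple decomposition of the diazo ester may take over. The fallback sets out from 7 and builds the same carbon framework by classical homologation:
- Wittig reaction with the ylide from (methoxymethyl)triphenylphosphonium chloride and KN(SiMe3)2 would give the enol ether F2.
- Aqueous acid would hydrolyse it to the arylacetaldehyde F3.
- Pinnick oxidation (NaClO2, NaH2PO4, 2-methylbut-2-ene) would give the arylacetic acid F4.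
- tert-Butyl 2,2,2-trichloroacetimidate with catalytic BF3·OEt2 would give the tert-butyl ester F5.
- Condensation with tert-butoxybis(dimethylamino)methane would give the enamino ester F6.
- Mild aqueous acid would hydrolyse F6 to 9, where the route is rejoined.

**Step 7.** The phenoxide may attack sulfur instead of carbon (sulfonyl transfer, returning the enolate), or may take an acyl group from ring B. A freed C2' phenoxide would then close onto C2 to a benzofuran. The fallback sets out from 9 and uses a halide leaving group, which removes the sulfur pathway. Oxalyl chloride and DMF would convert the enol into the β-chloroacrylate F7, which would react with 11 and K2CO3 to give 12.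

**Step 10.** Oxidative addition at the bromide flanked by two acyloxy groups may be slow, so that protodebromination competes. Allyl transposition could also deliver the 1,1-dimethylallyl isomer. The fallback sets out from 15 and separates the two problems. Stille coupling with allyltributylstannane would give the allyl compound F8. Cross-metathesis with 2-methylbut-2-ene and the second-generation Grubbs catalyst RuCl2(=CHPh)(PCy3)(H2IMes) would then give 17.

**Step 11.** Cleavage of the two hindered pivalates may be slow, leaving the pyranone exposed to methoxide long enough for ring opening at C2. The fallback sets out from 15 and reverses the order of the last two steps. Acid-catalysed methanolysis (HCl in MeOH, reflux) is permissible while no prenyl group is present, and would give the bromotriol F9. Stille coupling of the free triphenol with 16 would then give 18 directly.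

## Further compounds

F1 | step 9 | (E)-3-[3-(benzoyloxy)phenoxy]-2-[3-bromo-5-methoxy-2,4-bis(pivaloyloxy)phenyl]prop-2-enoyl chloride | O=C(Oc1cccc(O/C=C(/C(Cl)=O)c2cc(OC)c(OC(=O)C(C)(C)C)c(Br)c2OC(=O)C(C)(C)C)c1)c1ccccc1
F2 | step 5 | 2-bromo-6-methoxy-4-[(E)-2-methoxyethenyl]-1,3-phenylene bis(2,2-dimethylpropanoate) | CO/C=C/c1cc(OC)c(OC(=O)C(C)(C)C)c(Br)c1OC(=O)C(C)(C)C
F3 | step 5 | 2-[3-bromo-5-methoxy-2,4-bis(pivaloyloxy)phenyl]acetaldehyde | O=CCc1cc(OC)c(OC(=O)C(C)(C)C)c(Br)c1OC(=O)C(C)(C)C
F4 | step 5 | 2-[3-bromo-5-methoxy-2,4-bis(pivaloyloxy)phenyl]acetic acid | OC(=O)Cc1cc(OC)c(OC(=O)C(C)(C)C)c(Br)c1OC(=O)C(C)(C)C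
F5 | step 5 | tert-butyl 2-[3-bromo-5-methoxy-2,4-bis(pivaloyloxy)phenyl]acetate | CC(C)(C)OC(=O)Cc1cc(OC)c(OC(=O)C(C)(C)C)c(Br)c1OC(=O)C(C)(C)C
F6 | step 5 | tert-butyl (E)-2-[3-bromo-5-methoxy-2,4-bis(pivaloyloxy)phenyl]-3-(dimethylamino)prop-2-enoate | CN(C)/C=C(/C(=O)OC(C)(C)C)c1cc(OC)c(OC(=O)C(C)(C)C)c(Br)c1OC(=O)C(C)(C)C
F7 | step 7 | tert-butyl (E)-2-[3-bromo-5-methoxy-2,4-bis(pivaloyloxy)phenyl]-3-chloroprop-2-enoate | Cl/C=C(/C(=O)OC(C)(C)C)c1cc(OC)c(OC(=O)C(C)(C)C)c(Br)c1OC(=O)C(C)(C)C
F8 | step 10 | 7-(benzoyloxy)-3-[5-methoxy-2,4-bis(pivaloyloxy)-3-(prop-2-enyl)phenyl]chromen-4-one | COc1cc(-c2coc3cc(OC(=O)c4ccccc4)ccc3c2=O)c(OC(=O)C(C)(C)C)c(CC=C)c1OC(=O)C(C)(C)C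
F9 | step 11 | 3-(3-bromo-2,4-dihydroxy-5-methoxyphenyl)-7-hydroxychromen-4-one | COc1cc(-c2coc3cc(O)ccc3c2=O)c(O)c(Br)c1O
A1 | alternative 1 | 3-(5-methoxyfuran-3-yl)-7-(methoxymethoxy)chromen-4-one | COc1cc(-c2coc3cc(OCOC)ccc3c2=O)co1
A2 | alternative 1 | 4,4,5,5-tetramethyl-2-(5-methylhex-4-en-1-ynyl)-1,3,2-dioxaborolane | CC(C)=CCC#CB1OC(C)(C)C(C)(C)O1
A3 | alternative 1 | 3-[2-hydroxy-5-methoxy-3-(3-methylbut-2-enyl)-4-(4,4,5,5-tetramethyl-1,3,2-dioxaborolan-2-yl)phenyl]-7-(methoxymethoxy)chromen-4-one | COc1cc(-c2coc3cc(OCOC)ccc3c2=O)c(O)c(CC=C(C)C)c1B1OC(C)(C)C(C)(C)O1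
A4 | alternative 2 | 3-[2-fluoro-4-(methoxymethoxy)phenyl]-2-[5-methoxy-2,4-bis(methoxymethoxy)-3-(3-methylbut-2-enyl)phenyl]-3-oxopropanal (racemic, enolisable) | COCOc1ccc(C(=O)C(C=O)c2cc(OC)c(OCOC)c(CC=C(C)C)c2OCOC)c(F)c1
A5 | alternative 2 | 3-[5-methoxy-2,4-bis(methoxymethoxy)-3-(3-methylbut-2-enyl)phenyl]-7-(methoxymethoxy)chromen-4-one | COc1cc(-c2coc3cc(OCOC)ccc3c2=O)c(OCOC)c(CC=C(C)C)c1OCOC
A6 | alternative 3 | 3-tert-butoxy-4-methoxy-4-[(E)-2-[7-(methoxymethoxy)-4-oxochromen-3-yl]ethenyl]-2-(3-methylbut-2-enyl)cyclobut-2-en-1-one (racemic) | COC1(/C=C/c2coc3cc(OCOC)ccc3c2=O)C(=O)C(CC=C(C)C)=C1OC(C)(C)C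
A7 | alternative 3 | 3-[4-tert-butoxy-2-hydroxy-5-methoxy-3-(3-methylbut-2-enyl)phenyl]-7-(methoxymethoxy)chromen-4-one | COc1cc(-c2coc3cc(OCOC)ccc3c2=O)c(O)c(CC=C(C)C)c1OC(C)(C)C
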